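**Retrosynthetic overview** (indene numbering of the target: C1 CHMe, C2=C3 with Et on C3, C3a, C4 with Me and CO2H, C5 with Et and the dienyl arm, C6=C7 with Me on C7, C7a)
1. Target 25 ⇐ aldehyde acid 23: a Horner–Wadsworth–Emmons reaction with a cinnamylphosphonate builds the phenylbutadienyl arm on the C5 quaternary carbon.
2. Bicyclic acid 22 ⇐ ester 18: one flask forms the C3a–C4 bond (Ireland–Claisen rearrangement) and the C6=C7 double bond (ring-closing metathesis), so the cyclohexene is the last ring formed, on a preformed cyclopentene.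
3. Enabling feature: C4 carries the carboxyl group and is bonded to C3a, which is allylic to the C2=C3 bond of the five-membered ring (a γ,δ-unsaturated acid); C6 and C7 of the six-membered ring are alkene carbons hanging on C5 and C7a, so they can be joined as olefin termini.
4. Ester 18 ⇐ cyclopentenol 7 (from silyloxycyclopentenone 1: three-component coupling, elimination, α-ethylation, CBS reduction) + acid 17 (from ynone 10: transfer hydrogenation, hydroalumination–iodination, ethylation, Ireland–Claisen chirality transfer to the C5 quaternary centre).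
5. Ring order: cyclopentene (from the chiral pool, kept throughout), then cyclohexene (key step).

Key step: step 13

Remark: acid 17 is drawn as its expected major C-2 epimer; either epimer serves, because that carbon becomes trigonal again in step 13.

Step 1
Reactants: 1 (S)-4-[(tert-butyldimethylsilyl)oxy]cyclopent-2-en-1-one; 2 isopropenylmagnesium bromide
Product: 3 (2S,3R,4S)-4-[(tert-butyldimethylsilyl)oxy]-2-methyl-3-(prop-1-en-2-yl)cyclopentan-1-one
Conditions: CuBr·SMe2 (10 mol %), THF, −78 °C; then MeI, DMPU, −78 → −20 °C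
Reagents that add atoms: iodomethane, CI
Why: Copper-catalysed conjugate addition of the Grignard reagent should occur anti to the silyloxy group and the resulting enolate should be C-methylated anti to the new isopropenyl group (three-component coupling on a 4-oxygenated cyclopentenone), which sets the trans,trans array.

Step 2
Reactants: 3 (2S,3R,4S)-4-[(tert-butyldimethylsilyl)oxy]-2-methyl-3-(prop-1-en-2-yl)cyclopentan-1-one
Product: 4 (4R,5S)-5-methyl-4-(prop-1-en-2-yl)cyclopent-2-en-1-one
Conditions: DBU, CH2Cl2, 0 °C
Reagents that add atoms: none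
Why: E1cB elimination of the β-silyloxy group should give the conjugated enone without touching the two stereocentres, the α-methyl group already being in its more stable trans position.

Step 3
Reactants: 4 (4R,5S)-5-methyl-4-(prop-1-en-2-yl)cyclopent-2-en-1-one
Product: 5 (4S,5S)-2-iodo-5-methyl-4-(prop-1-en-2-yl)cyclopent-2-en-1-one
Conditions: I2, pyridine, CH2Cl2, 0 → 25 °C
Reagents that add atoms: iodine, II
Why: α-Iodination of a cyclic enone by the pyridine/iodine addition–iodination–elimination sequence is general and should leave the isolated isopropenyl group alone.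

Step 4
Reactants: 5 (4S,5S)-2-iodo-5-methyl-4-(prop-1-en-2-yl)cyclopent-2-en-1-one
Product: 6 (4R,5S)-2-ethyl-5-methyl-4-(prop-1-en-2-yl)cyclopent-2-en-1-one
Conditions: Et2Zn, Pd(dppf)Cl2 (5 mol %), THF, 50 °C
Reagents that add atoms: diethylzinc, CC[Zn]CC
Why: Negishi coupling of an α-iodoenone with an alkylzinc reagent should install the ethyl group, the bidentate phosphine suppressing β-hydride elimination, with no stereocentre involved.

Step 5
Reactants: 6 (4R,5S)-2-ethyl-5-methyl-4-(prop-1-en-2-yl)cyclopent-2-en-1-one
Product: 7 (1S,4R,5S)-2-ethyl-5-methyl-4-(prop-1-en-2-yl)cyclopent-2-en-1-ol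
Conditions: (R)-2-methyl-CBS-oxazaborolidine (20 mol %), catecholborane, toluene, −78 °C; then H2O
Reagents that add atoms: none
Why: In the CBS reduction the catalyst should bind the ketone with the α-ethylvinyl side as the large group and deliver hydride anti to the adjacent methyl group, which is also the substrate-preferred face, so the new carbinol centre is cis to the methyl and trans to the isopropenyl group, while catecholborane should not hydroborate the alkenes at this temperature.

Step 6
Reactants: 8 3,3-diethoxyprop-1-yne; 9 N-methoxy-N-methylacetamide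
Product: 10 5,5-diethoxypent-3-yn-2-one
Conditions: n-BuLi, THF, −78 °C; then 9, −78 → 0 °C; H2O
Reagents that add atoms: none
Why: Acylation of a lithium acetylide with a Weinreb amide should stop at the ketone because the chelated tetrahedral adduct survives until work-up.

Step 7
Reactants: 10 5,5-diethoxypent-3-yn-2-one
Product: 11 (R)-5,5-diethoxypent-3-yn-2-ol
Conditions: RuCl[(R,R)-TsDPEN](p-cymene) (1 mol %), i-PrOH, 25 °C
Reagents that add atoms: none
Why: Asymmetric transfer hydrogenation of an alkynyl methyl ketone with the (R,R)-diamine ruthenium complex should give the (R)-carbinol, the alkyne playing the part that the aryl group plays in acetophenone.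

Step 8
Reactants: 11 (R)-5,5-diethoxypent-3-yn-2-ol
Product: 12 (2R,3Z)-5,5-diethoxy-4-iodopent-3-en-2-ol
Conditions: NaAlH2(OCH2CH2OMe)2, THF, 0 °C; then I2, −78 °C
Reagents that add atoms: iodine, II
Why: Alkoxide-directed trans-hydroalumination should place aluminium on the distal alkyne carbon in a five-membered aluminate, and iodinolysis with retention should give the (Z)-iodoalkene, the low temperature keeping the alkenylaluminate from expelling ethoxide.

Step 9
Reactants: 12 (2R,3Z)-5,5-diethoxy-4-iodopent-3-en-2-ol
Product: 13 (2R,3E)-5,5-diethoxy-4-ethylpent-3-en-2-ol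
Conditions: Et2Zn, Pd(dppf)Cl2 (5 mol %), THF, 40 °C
Reagents that add atoms: diethylzinc, CC[Zn]CC
Why: Negishi coupling with retention of alkene geometry should put the ethyl group cis to the carbinol carbon, giving the (E)-trisubstituted alkene.

Step 10
Reactants: 13 (2R,3E)-5,5-diethoxy-4-ethylpent-3-en-2-ol
Product: 14 (2R,3E)-5,5-diethoxy-4-ethylpent-3-en-2-yl propanoate
Conditions: EtCOCl, pyridine, DMAP (cat.), CH2Cl2, 0 °C
Reagents that add atoms: propanoyl chloride, CCC(Cl)=O
Why: Acylation of a secondary alcohol with an acid chloride under nucleophilic catalysis should proceed without touching the stereocentre or the acetal.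

Step 11
Reactants: 14 (2R,3E)-5,5-diethoxy-4-ethylpent-3-en-2-yl propanoate
Product: 17 (2S,3S,4E)-3-(diethoxymethyl)-3-ethyl-2-methylhex-4-enoic acid, via silyl ketene acetal 15 (not isolated), via trimethylsilyl ester 16 (not isolated)
Conditions: LiN(iPr)2, Me3SiCl, THF, −78 → 50 °C; then pH 6 buffer
Reagents that add atoms: none
Why: The Ireland–Claisen rearrangement through a chair transition state with the carbinol methyl group equatorial should transfer the (R)-carbinol chirality to the new quaternary centre (3S) and give the (E)-propenyl group.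

Step 12
Reactants: 17 (2S,3S,4E)-3-(diethoxymethyl)-3-ethyl-2-methylhex-4-enoic acid; 7 (1S,4R,5S)-2-ethyl-5-methyl-4-(prop-1-en-2-yl)cyclopent-2-en-1-ol
Product: 18 (1S,4R,5S)-2-ethyl-5-methyl-4-(prop-1-en-2-yl)cyclopent-2-en-1-yl (2S,3S,4E)-3-(diethoxymethyl)-3-ethyl-2-methylhex-4-enoate
Conditions: 2,4,6-trichlorobenzoyl chloride, Et3N, THF, 25 °C; then 7, DMAP, toluene, 40 °C
Reagents that add atoms: none
Why: Yamaguchi esterification (mixed anhydride, then acyl transfer by DMAP) should join the hindered acid and the hindered secondary alcohol with retention at the carbinol centre.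

Step 13
Reactants: 18 (1S,4R,5S)-2-ethyl-5-methyl-4-(prop-1-en-2-yl)cyclopent-2-en-1-yl (2S,3S,4E)-3-(diethoxymethyl)-3-ethyl-2-methylhex-4-enoate
Product: 22 (1R,3aR,4R,5S,7aS)-5-(diethoxymethyl)-3,5-diethyl-1,4,7-trimethyl-3a,4,5,7a-tetrahydro-1H-indene-4-carboxylic acid, via silyl ketene acetal 19 (not isolated), via rearranged silyl ester 20 (not isolated), via bicyclic silyl ester 21 (not isolated)
Conditions: KN(SiMe3)2, Me3SiCl, toluene, −78 °C; then second-generation Hoveyda–Grubbs catalyst RuCl2(H2IMes)(=CH-C6H4-2-OiPr) (5 mol %), −78 → 80 °C; pH 6 buffer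
Reagents that add atoms: none
Why: Enolisation with internal silyl quench should give the (Z)-silyl ketene acetal 19 (quaternary carbon syn to OSiMe3, methyl syn to the cyclopentenyl oxygen, which avoids allylic strain with the bulky alkoxy group); on warming, a suprafacial [3,3]-sigmatropic shift (Ireland–Claisen rearrangement, the closest known reaction type, here run in one flask with ring-closing metathesis) joins the enolate carbon to the ring CH at the far end of the allyl unit and moves the ring double bond to its final position, and the ruthenium carbene then joins the isopropenyl and propenyl termini with loss of propene. The sigmatropic step closes no ring; the cyclohexene is closed by olefin metathesis of a 1,1-disubstituted with a 1,2-disubstituted alkene, and because the two arms sit trans on the cyclopentene only the trans-fused six-membered ring can form. The ring-fusion centre C3a is set by 1,3-chirality transfer from the carbinol carbon, the new bond forming on the face that carried the oxygen, cis to the ring methyl and trans to the isopropenyl group. The quaternary centre C4 is set by the ketene acetal geometry together with a boat-like transition state: the chair would hold the silyloxy-bearing carbon over the ring face that carries the cis methyl group, while the boat leaves the bulky quaternary substituent outside the ring. The step needs (Z)-selective enolisation and chemoselective metathesis; the size difference between methyl and the quaternary carbon should secure the first, and the inertness of the tetrasubstituted ketene acetal and the trisubstituted ring alkene, with only one alkene pair able to give an unstrained ring, the second.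

Step 14
Reactants: 22 (1R,3aR,4R,5S,7aS)-5-(diethoxymethyl)-3,5-diethyl-1,4,7-trimethyl-3a,4,5,7a-tetrahydro-1H-indene-4-carboxylic acid
Product: 23 (1R,3aR,4R,5S,7aS)-3,5-diethyl-5-formyl-1,4,7-trimethyl-3a,4,5,7a-tetrahydro-1H-indene-4-carboxylic acid
Conditions: PPTS, acetone/H2O, 50 °C
Reagents that add atoms: water, O
Why: Mild acid hydrolysis of the diethyl acetal should free the aldehyde, which has no α-hydrogen to epimerise and will sit largely as the cyclic lactol with the cis carboxyl group, of no consequence for step 15.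

Step 15
Reactants: 23 (1R,3aR,4R,5S,7aS)-3,5-diethyl-5-formyl-1,4,7-trimethyl-3a,4,5,7a-tetrahydro-1H-indene-4-carboxylic acid; 24 diethyl [(2E)-3-phenylprop-2-en-1-yl]phosphonate
Product: 25 (1R,3aR,4R,5S,7aS)-3,5-diethyl-1,4,7-trimethyl-5-[(1E,3E)-4-phenylbuta-1,3-dien-1-yl]-3a,4,5,7a-tetrahydro-1H-indene-4-carboxylic acid
Conditions: LiN(SiMe3)2 (2.5 equiv), THF, −78 → 25 °C; then 1 M HCl
Reagents that add atoms: none
Why: In the Horner–Wadsworth–Emmons reaction the excess base should open the lactol to the aldehyde carboxylate, and the allylic phosphonate anion should give the new (E)-double bond while its (E)-styryl unit is kept.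

**Compound list**
1 | (S)-4-[(tert-butyldimethylsilyl)oxy]cyclopent-2-en-1-one | O=C1C=C[C@@H](O[Si](C)(C)C(C)(C)C)C1 | starting material
2 | isopropenylmagnesium bromide | C=C(C)[Mg]Br | starting material
3 | (2S,3R,4S)-4-[(tert-butyldimethylsilyl)oxy]-2-methyl-3-(prop-1-en-2-yl)cyclopentan-1-one | O=C1[C@@H](C)[C@H](C(C)=C)[C@@H](O[Si](C)(C)C(C)(C)C)C1 | intermediate
4 | (4R,5S)-5-methyl-4-(prop-1-en-2-yl)cyclopent-2-en-1-one | O=C1C=C[C@@H](C(C)=C)[C@@H]1C | intermediate
5 | (4S,5S)-2-iodo-5-methyl-4-(prop-1-en-2-yl)cyclopent-2-en-1-one | O=C1C(I)=C[C@@H](C(C)=C)[C@@H]1C | intermediate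
6 | (4R,5S)-2-ethyl-5-methyl-4-(prop-1-en-2-yl)cyclopent-2-en-1-one | O=C1C(CC)=C[C@@H](C(C)=C)[C@@H]1C | intermediate
7 | (1S,4R,5S)-2-ethyl-5-methyl-4-(prop-1-en-2-yl)cyclopent-2-en-1-ol | CCC1=C[C@@H](C(C)=C)[C@H](C)[C@@H]1O | intermediate
8 | 3,3-diethoxyprop-1-yne | C#CC(OCC)OCC | starting material
9 | N-methoxy-N-methylacetamide | CC(=O)N(C)OC | starting material
10 | 5,5-diethoxypent-3-yn-2-one | CC(=O)C#CC(OCC)OCC | intermediate
11 | (R)-5,5-diethoxypent-3-yn-2-ol | C[C@@H](O)C#CC(OCC)OCC | intermediate
12 | (2R,3Z)-5,5-diethoxy-4-iodopent-3-en-2-ol | C[C@@H](O)/C=C(\I)C(OCC)OCC | intermediate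
13 | (2R,3E)-5,5-diethoxy-4-ethylpent-3-en-2-ol | C[C@@H](O)/C=C(\CC)C(OCC)OCC | intermediate
14 | (2R,3E)-5,5-diethoxy-4-ethylpent-3-en-2-yl propanoate | CCC(=O)O[C@H](C)/C=C(\CC)C(OCC)OCC | intermediate
15 | O-trimethylsilyl ketene acetal of 14, (E) at the new double bond (methyl cis to the allylic oxygen) | C/C=C(/O[Si](C)(C)C)O[C@H](C)/C=C(\CC)C(OCC)OCC | intermediate
16 | trimethylsilyl (2S,3S,4E)-3-(diethoxymethyl)-3-ethyl-2-methylhex-4-enoate | C/C=C/[C@](CC)(C(OCC)OCC)[C@H](C)C(=O)O[Si](C)(C)C | intermediate
17 | (2S,3S,4E)-3-(diethoxymethyl)-3-ethyl-2-methylhex-4-enoic acid | C/C=C/[C@](CC)(C(OCC)OCC)[C@H](C)C(=O)O | intermediate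
18 | (1S,4R,5S)-2-ethyl-5-methyl-4-(prop-1-en-2-yl)cyclopent-2-en-1-yl (2S,3S,4E)-3-(diethoxymethyl)-3-ethyl-2-methylhex-4-enoate | CCC1=C[C@@H](C(C)=C)[C@H](C)[C@@H]1OC(=O)[C@@H](C)[C@@](CC)(C(OCC)OCC)/C=C/C | intermediate
19 | O-trimethylsilyl ketene acetal of 18, (Z) at the new double bond (quaternary carbon syn to OSiMe3, methyl syn to the ring oxygen) | CCC1=C[C@@H](C(C)=C)[C@H](C)[C@@H]1O/C(O[Si](C)(C)C)=C(\C)[C@@](CC)(C(OCC)OCC)/C=C/C | intermediate
20 | trimethylsilyl (2R,3S,4E)-3-(diethoxymethyl)-3-ethyl-2-[(1R,4R,5S)-2-ethyl-4-methyl-5-(prop-1-en-2-yl)cyclopent-2-en-1-yl]-2-methylhex-4-enoate | CCC1=C[C@@H](C)[C@H](C(C)=C)[C@H]1[C@@](C)(C(=O)O[Si](C)(C)C)[C@@](CC)(C(OCC)OCC)/C=C/C | intermediate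
21 | trimethylsilyl ester of 22 | CCC1=C[C@@H](C)[C@@H]2C(C)=C[C@@](C(OCC)OCC)(CC)[C@](C)(C(=O)O[Si](C)(C)C)[C@@H]12 | intermediate
22 | (1R,3aR,4R,5S,7aS)-5-(diethoxymethyl)-3,5-diethyl-1,4,7-trimethyl-3a,4,5,7a-tetrahydro-1H-indene-4-carboxylic acid | CCC1=C[C@@H](C)[C@@H]2C(C)=C[C@@](C(OCC)OCC)(CC)[C@](C)(C(=O)O)[C@@H]12 | intermediate
23 | (1R,3aR,4R,5S,7aS)-3,5-diethyl-5-formyl-1,4,7-trimethyl-3a,4,5,7a-tetrahydro-1H-indene-4-carboxylic acid (open form of the lactol) | CCC1=C[C@@H](C)[C@@H]2C(C)=C[C@@](C=O)(CC)[C@](C)(C(=O)O)[C@@H]12 | intermediate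
24 | diethyl [(2E)-3-phenylprop-2-en-1-yl]phosphonate | CCOP(=O)(C/C=C/c1ccccc1)OCC | starting material
25 | (1R,3aR,4R,5S,7aS)-3,5-diethyl-1,4,7-trimethyl-5-[(1E,3E)-4-phenylbuta-1,3-dien-1-yl]-3a,4,5,7a-tetrahydro-1H-indene-4-carboxylic acid | CCC1=C[C@@H](C)[C@@H]2C(C)=C[C@@](/C=C/C=C/c3ccccc3)(CC)[C@](C)(C(=O)O)[C@@H]12 | target

**Total step count:** 15
**Longest linear sequence:** 10 steps (steps 6 to 15)

**Steps most likely to fail**

Step 13. The enolisation of the α,α-disubstituted ester may not be geometrically clean, or part of the material may pass through the chair transition state; either would erode the configuration of the acid-bearing quaternary carbon. The ruthenium carbene may also initiate slowly at two hindered alkenes or be poisoned by silylamine residues. The fallback takes the quaternary-centre problem out of the rearrangement; it sets out from 13 (with 7) and returns at 22. Johnson–Claisen rearrangement of 13 with triethyl orthoacetate (propanoic acid cat., 135 °C) should give ethyl (3R,4E)-3-(diethoxymethyl)-3-ethylhex-4-enoate F1 with the same chirality transfer. Saponification (KOH, EtOH/H2O) should give (3R,4E)-3-(diethoxymethyl)-3-ethylhex-4-enoic acid F2, and Yamaguchi esterification with 7 the ester F3. The same one-flask rearrangement and metathesis, now through a ketene acetal with no geometry issue at a future quaternary carbon, should give the 4-desmethyl analogue of 22 F4. C-methylation of its dianion (LiN(iPr)2, 2.2 equiv, THF, −78 → 0 °C; MeI) should occur on the face opposite the pseudoaxial diethoxymethyl group and lead back to 22.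

Step 15. The aldehyde is flanked by two quaternary carbons and masked as a lactol, so the olefination may stall or lose (E)-selectivity. The fallback sets out from 23 and returns at 25. Takai olefination (CrCl2, CHI3, THF, 0 °C) should give the 5-[(E)-2-iodoethenyl] acid F5, and Suzuki coupling with (E)-2-phenylethenylboronic acid (Pd(PPh3)4, K2CO3, THF/H2O, 50 °C) should then build the diene with both geometries fixed by the partners.

Step 8. The alkenylaluminate may expel ethoxide to give an alkoxyallene, or the hydroalumination may lose regiocontrol next to the acetal. The fallback sets out from 10 and returns at 13. Conjugate hydroiodination of the ynone (LiI, AcOH, MeCN, 25 °C) should give (3Z)-5,5-diethoxy-4-iodopent-3-en-2-one F6 by anti addition. Negishi coupling (Et2Zn, Pd(dppf)Cl2) should give (3E)-5,5-diethoxy-4-ethylpent-3-en-2-one F7, and CBS reduction with (S)-2-methyl-CBS-oxazaborolidine and catecholborane should set the (R)-carbinol of 13.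

**Further compounds**
F1 | step 13 | ethyl (3R,4E)-3-(diethoxymethyl)-3-ethylhex-4-enoate | C/C=C/[C@](CC)(C(OCC)OCC)CC(=O)OCC
F2 | step 13 | (3R,4E)-3-(diethoxymethyl)-3-ethylhex-4-enoic acid | C/C=C/[C@](CC)(C(OCC)OCC)CC(=O)O
F3 | step 13 | (1S,4R,5S)-2-ethyl-5-methyl-4-(prop-1-en-2-yl)cyclopent-2-en-1-yl (3R,4E)-3-(diethoxymethyl)-3-ethylhex-4-enoate | CCC1=C[C@@H](C(C)=C)[C@H](C)[C@@H]1OC(=O)C[C@@](CC)(C(OCC)OCC)/C=C/C
F4 | step 13 | 4-desmethyl analogue of 22 (hydrogen in place of the methyl group on the acid-bearing carbon) | CCC1=C[C@@H](C)[C@@H]2C(C)=C[C@@](C(OCC)OCC)(CC)[C@H](C(=O)O)[C@@H]12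
F5 | step 15 | 5-[(E)-2-iodoethenyl] analogue of 25 (iodoethenyl in place of the phenylbutadienyl group) | CCC1=C[C@@H](C)[C@@H]2C(C)=C[C@@](/C=C/I)(CC)[C@](C)(C(=O)O)[C@@H]12
F6 | step 8 | (3Z)-5,5-diethoxy-4-iodopent-3-en-2-one | CC(=O)/C=C(\I)C(OCC)OCC
F7 | step 8 | (3E)-5,5-diethoxy-4-ethylpent-3-en-2-one | CC(=O)/C=C(\CC)C(OCC)OCC
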